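The whole route rests on a [3+3] disconnection of the 2,2,6,6-tetrasubstituted 2H-pyran-3(6H)-one ring at O1–C2 (ring oxygen to the later quaternary carbon) and at C4–C5. The key step joins a silyl enol ether diazoacetoacetate (C2–C3(=O)–C4) with 2-hydroxy-2-methylpropanal (O1–C6Me2–C5) in one flask: a Mukaiyama aldol makes C4–C5 and a rhodium-carbene O–H insertion by the tertiary hydroxyl makes O1–C2. It exploits the ring ketone C3, which lies between both new bonds, and the non-enolisable gem-dimethyl carbinol C6. Elimination gives the C4=C5 enone, the allyl ester sets the quaternary centre by decarboxylative asymmetric allylation, and the allyl group carries the chain by B-alkyl Suzuki coupling.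

Key step: step 4

Assumption: the sense of induction in step 6 is taken from 2-alkylcycloalkanone enolates with the same ligand; should the ring oxygen invert it, the (R)-ligand is used and nothing else changes.

Step 1
Reactants: 1 2-methylbut-3-en-2-ol
Product: 2 2-hydroxy-2-methylpropanal
Conditions: O3, CH2Cl2, −78 °C; Me2S, −78 °C to rt; distilled and used fresh
Reagents that add atoms: ozone, [O-][O+]=O
Why: Ozonolysis with reductive work-up cleaves the only C=C bond, leaves the tertiary alcohol untouched and should give the non-enolisable α-hydroxy aldehyde, which is freed from formaldehyde by distillation and used soon because it dimerises.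

Step 2
Reactants: 3 allyl acetoacetate (prop-2-enyl 3-oxobutanoate)
Product: 4 allyl 2-diazo-3-oxobutanoate
Conditions: 4-acetamidobenzenesulfonyl azide, Et3N, MeCN, 0 °C to rt
Reagents that add atoms: 4-acetamidobenzenesulfonyl azide, CC(=O)Nc1ccc(cc1)S(=O)(=O)N=[N+]=[N-]
Why: Regitz diazo transfer to the doubly activated methylene of the β-keto ester is fast and clean under amine base.

Step 3
Reactants: 4 allyl 2-diazo-3-oxobutanoate
Product: 5 allyl 3-(tert-butyldimethylsilyloxy)-2-diazobut-3-enoate
Conditions: TBSOTf, Et3N, CH2Cl2, 0 °C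
Reagents that add atoms: tert-butyldimethylsilyl trifluoromethanesulfonate, CC(C)(C)[Si](C)(C)OS(=O)(=O)C(F)(F)F
Why: Soft enolisation and O-silylation of the acetyl group with silyl triflate and amine leaves the diazo group intact and turns the former acetyl CH3 into a nucleophilic enol ether carbon.

Step 4
Reactants: 5 allyl 3-(tert-butyldimethylsilyloxy)-2-diazobut-3-enoate; 2 2-hydroxy-2-methylpropanal (1.2 equiv)
Product: 7 allyl 5-(tert-butyldimethylsilyloxy)-6,6-dimethyl-3-oxooxane-2-carboxylate as a racemic mixture of diastereomers, via silyloxy hydroxy diazo keto ester 6 (not isolated)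
Conditions: Zn(OTf)2 (3 mol %), CH2Cl2, rt until 5 is consumed; then Rh2(OAc)4 (1 mol %), 40 °C
Reagents that add atoms: none
Why: Zn(OTf)2 chelates and activates the hydroxy aldehyde, the terminal CH2 of the silyl enol ether adds to it (Mukaiyama aldol) with transfer of the silyl group to the new secondary oxygen and with the diazo group untouched, which makes the C4–C5 bond; Rh2(OAc)4 then expels N2 and the electrophilic keto ester carbenoid is captured by the free tertiary hydroxyl (oxonium ylide, then proton shift), which makes the O1–C2 bond. The closest known reaction types are the Lewis-acid Mukaiyama aldol of 3-silyloxy-2-diazobut-3-enoates with aldehydes and the carbenoid O–H insertion cyclisation of hydroxy diazo keto esters. The one ring formed, the oxane, is closed at the O–C bond by attack of the tethered hydroxyl on the carbenoid carbon, a six-membered closure that needs no alkene geometry. The two new stereocentres (C2 and C5) are not controlled and need not be, because C5 becomes sp2 in step 5 and C2 is reset in step 6. The step needs the silyl group on the C5 oxygen and not on the tertiary one, since a free C5 hydroxyl would close a five-membered furanone instead; the intramolecular silyl shift within the zinc aldolate and the bulk of the tertiary alcohol should secure this. Carbenoid C–H insertion is not expected to compete because the carbon in the favoured 1,5-position is the hydrogen-free C6.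

Step 5
Reactants: 7 allyl 5-(tert-butyldimethylsilyloxy)-6,6-dimethyl-3-oxooxane-2-carboxylate
Product: 9 racemic allyl 2,6,6-trimethyl-3-oxo-3,6-dihydro-2H-pyran-2-carboxylate, via C-methylated silyloxy oxanone 8 (not isolated)
Conditions: MeI, K2CO3, acetone, rt; volatiles removed; DBU, toluene, 60 °C
Reagents that add atoms: iodomethane, CI
Why: C-alkylation of the cyclic β-keto ester enolate makes C2 quaternary, after which C4 is the only acidic position and base expels the β-silyloxy group (E1cB elimination) to give the C4=C5 enone; the racemic C2 centre is reset in step 6.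

Step 6
Reactants: 9 racemic allyl 2,6,6-trimethyl-3-oxo-3,6-dihydro-2H-pyran-2-carboxylate
Product: 10 (2S)-2-allyl-2,6,6-trimethyl-2H-pyran-3(6H)-one
Conditions: Pd2(dba)3 (2.5 mol %), (S)-t-BuPHOX [(S)-4-tert-butyl-2-(2-diphenylphosphanylphenyl)-4,5-dihydrooxazole] (6.25 mol %), toluene, 25–40 °C
Reagents that add atoms: none
Why: Decarboxylative asymmetric allylic alkylation (Tsuji-type, Pd/PHOX): ionisation of the allyl ester and loss of CO2 turn both enantiomers of 9 into one achiral palladium dienolate that can only be allylated at C2, and the chiral ligand directs the allyl group to one face, expected by analogy with 2-alkylcycloalkanone enolates to give the (S)-configured quaternary centre.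

Step 7
Reactants: 11 4-methoxy-3-methylphenol
Product: 12 triisopropyl(4-methoxy-3-methylphenoxy)silane
Conditions: TIPSCl, imidazole, DMF, rt
Reagents that add atoms: chlorotriisopropylsilane, CC(C)[Si](Cl)(C(C)C)C(C)C
Why: Silyl ether formation with a bulky silyl chloride protects the phenol against organolithium, organoaluminium and oxidising conditions and gives a group that is a poor ortho-director.

Step 8
Reactants: 12 triisopropyl(4-methoxy-3-methylphenoxy)silane
Product: 14 [2-methoxy-3-methyl-5-(triisopropylsilyloxy)phenyl]methanol, via aryllithium 13 (not isolated)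
Conditions: n-BuLi, TMEDA, Et2O, 0 °C to rt; (CH2O)n, −78 °C to rt; aq. NH4Cl
Reagents that add atoms: paraformaldehyde (formaldehyde unit), C=O
Why: Directed ortho-metalation: the methoxy group directs lithiation to its only free ortho position, the bulky silyloxy group should not compete, and the aryllithium adds to formaldehyde.

Step 9
Reactants: 14 [2-methoxy-3-methyl-5-(triisopropylsilyloxy)phenyl]methanol
Product: 15 [3-(chloromethyl)-4-methoxy-5-methylphenoxy]triisopropylsilane
Conditions: SOCl2, pyridine, CH2Cl2, 0 °C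
Reagents that add atoms: thionyl chloride, ClS(Cl)=O
Why: Chlorodehydroxylation of the electron-rich benzylic alcohol with thionyl chloride under base buffering proceeds readily at low temperature and spares the aryl silyl ether.

Step 10
Reactants: 16 but-3-yn-1-ol (1.3 equiv); 15 [3-(chloromethyl)-4-methoxy-5-methylphenoxy]triisopropylsilane
Product: 18 (3E)-5-[2-methoxy-3-methyl-5-(triisopropylsilyloxy)phenyl]-3-methylpent-3-en-1-ol, via alkenylalane 17 (not isolated)
Conditions: AlMe3 (3 equiv), Cp2ZrCl2 (25 mol %), CH2Cl2, 0 °C to rt; volatiles removed; then 15, Pd(PPh3)4 (5 mol %), THF, rt; aq. HCl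
Reagents that add atoms: trimethylaluminium, C[Al](C)C
Why: Zirconium-catalysed carboalumination adds methyl and aluminium syn across the terminal alkyne (methyl to the internal carbon), and the alkenylalane couples with the benzylic chloride under zerovalent palladium catalysis with retention (Negishi-type coupling), which fixes the E trisubstituted alkene.

Step 11
Reactants: 18 (3E)-5-[2-methoxy-3-methyl-5-(triisopropylsilyloxy)phenyl]-3-methylpent-3-en-1-ol
Product: 19 (3E)-5-[2-methoxy-3-methyl-5-(triisopropylsilyloxy)phenyl]-3-methylpent-3-enal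
Conditions: Dess–Martin periodinane, NaHCO3, CH2Cl2, 0 °C; used at once
Reagents that add atoms: none
Why: Dess–Martin oxidation under bicarbonate buffer should give the β,γ-unsaturated aldehyde without acid or base strong enough to move the double bond into conjugation.

Step 12
Reactants: 19 (3E)-5-[2-methoxy-3-methyl-5-(triisopropylsilyloxy)phenyl]-3-methylpent-3-enal
Product: 20 (6E)-8-[2-methoxy-3-methyl-5-(triisopropylsilyloxy)phenyl]-6-methyloct-6-en-2-yn-4-ol (racemic at C4)
Conditions: 1-propynylmagnesium bromide (CH3C≡CMgBr), THF, −78 °C; aq. NH4Cl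
Reagents that add atoms: 1-propynylmagnesium bromide, CC#C[Mg]Br
Why: 1,2-Addition of the weakly basic alkynyl Grignard reagent at low temperature should outpace enolisation of the sensitive aldehyde, and the new carbinol centre may be racemic because it is oxidised in step 15.

Step 13
Reactants: 20 (6E)-8-[2-methoxy-3-methyl-5-(triisopropylsilyloxy)phenyl]-6-methyloct-6-en-2-yn-4-ol
Product: 22 (2E,6E)-2-iodo-8-[2-methoxy-3-methyl-5-(triisopropylsilyloxy)phenyl]-6-methylocta-2,6-dien-4-ol, via alkenylzirconocene 21 (not isolated)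
Conditions: Cp2Zr(H)Cl (3 equiv), THF, rt to 40 °C; then I2, 0 °C
Reagents that add atoms: iodine, II
Why: Hydrozirconation–iodination: Zr–H adds syn across the alkyne and, with excess reagent, zirconium settles on the less hindered methyl-bearing carbon away from the bulky zirconium alkoxide, and iodinolysis with retention gives the vinyl iodide with iodine trans to the carbinol carbon.

Step 14
Reactants: 10 (2S)-2-allyl-2,6,6-trimethyl-2H-pyran-3(6H)-one; 22 (2E,6E)-2-iodo-8-[2-methoxy-3-methyl-5-(triisopropylsilyloxy)phenyl]-6-methylocta-2,6-dien-4-ol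
Product: 24 (2S)-2-[(4E,8E)-6-hydroxy-10-[2-methoxy-3-methyl-5-(triisopropylsilyloxy)phenyl]-4,8-dimethyldeca-4,8-dien-1-yl]-2,6,6-trimethyl-2H-pyran-3(6H)-one (mixture of carbinol epimers), via B-alkyl-9-BBN borane 23 (not isolated)
Conditions: 9-BBN dimer (0.55 equiv), THF, 0 °C to rt; then 22, Pd(dppf)Cl2 (5 mol %), AsPh3, K3PO4 (3 M aq.), DMF, rt
Reagents that add atoms: none
Why: 9-BBN hydroborates the monosubstituted alkene far faster than it reduces the hindered conjugated ketone, and the B-alkyl Suzuki–Miyaura coupling with the vinyl iodide proceeds with retention of alkene geometry under mild aqueous phosphate, leaving the quaternary centre untouched.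

Step 15
Reactants: 24 (2S)-2-[(4E,8E)-6-hydroxy-10-[2-methoxy-3-methyl-5-(triisopropylsilyloxy)phenyl]-4,8-dimethyldeca-4,8-dien-1-yl]-2,6,6-trimethyl-2H-pyran-3(6H)-one
Product: 25 (2S)-2-[(4E,8E)-10-[2-methoxy-3-methyl-5-(triisopropylsilyloxy)phenyl]-4,8-dimethyl-6-oxodeca-4,8-dien-1-yl]-2,6,6-trimethyl-2H-pyran-3(6H)-one
Conditions: Dess–Martin periodinane, NaHCO3, CH2Cl2, 0 °C
Reagents that add atoms: none
Why: Dess–Martin oxidation converts the secondary allylic alcohol into the E enone under buffered, non-basic conditions that should not isomerise the β,γ-double bond.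

Step 16
Reactants: 25 (2S)-2-[(4E,8E)-10-[2-methoxy-3-methyl-5-(triisopropylsilyloxy)phenyl]-4,8-dimethyl-6-oxodeca-4,8-dien-1-yl]-2,6,6-trimethyl-2H-pyran-3(6H)-one
Product: 26 (2S)-2-[(4E,8E)-10-(5-hydroxy-2-methoxy-3-methylphenyl)-4,8-dimethyl-6-oxodeca-4,8-dien-1-yl]-2,6,6-trimethyl-2H-pyran-3(6H)-one (CNP0160516.1)
Conditions: TBAF, AcOH (1:1), THF, 0 °C
Reagents that add atoms: none
Why: Desilylation with fluoride buffered by acetic acid cleaves the aryl silyl ether without exposing the skipped enone to free base.

Compound list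
1 | 2-methylbut-3-en-2-ol | CC(C)(O)C=C | starting material
2 | 2-hydroxy-2-methylpropanal | CC(C)(O)C=O | intermediate
3 | allyl acetoacetate | CC(=O)CC(=O)OCC=C | starting material
4 | allyl 2-diazo-3-oxobutanoate | CC(=O)C(=[N+]=[N-])C(=O)OCC=C | intermediate
5 | allyl 3-(tert-butyldimethylsilyloxy)-2-diazobut-3-enoate | C=C(O[Si](C)(C)C(C)(C)C)C(=[N+]=[N-])C(=O)OCC=C | intermediate
6 | allyl 5-(tert-butyldimethylsilyloxy)-2-diazo-6-hydroxy-6-methyl-3-oxoheptanoate (racemic, not isolated) | CC(C)(O)C(O[Si](C)(C)C(C)(C)C)CC(=O)C(=[N+]=[N-])C(=O)OCC=C | intermediate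
7 | allyl 5-(tert-butyldimethylsilyloxy)-6,6-dimethyl-3-oxooxane-2-carboxylate (racemic, mixture of C2/C5 diastereomers) | C=CCOC(=O)C1OC(C)(C)C(O[Si](C)(C)C(C)(C)C)CC1=O | intermediate
8 | allyl 5-(tert-butyldimethylsilyloxy)-2,6,6-trimethyl-3-oxooxane-2-carboxylate (racemic diastereomers, not isolated) | C=CCOC(=O)C1(C)OC(C)(C)C(O[Si](C)(C)C(C)(C)C)CC1=O | intermediate
9 | allyl 2,6,6-trimethyl-3-oxo-3,6-dihydro-2H-pyran-2-carboxylate (racemic) | C=CCOC(=O)C1(C)OC(C)(C)C=CC1=O | intermediate
10 | (2S)-2-allyl-2,6,6-trimethyl-2H-pyran-3(6H)-one | C=CC[C@]1(C)OC(C)(C)C=CC1=O | intermediate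
11 | 4-methoxy-3-methylphenol | COc1ccc(O)cc1C | starting material
12 | triisopropyl(4-methoxy-3-methylphenoxy)silane | COc1ccc(O[Si](C(C)C)(C(C)C)C(C)C)cc1C | intermediate
13 | [2-methoxy-3-methyl-5-(triisopropylsilyloxy)phenyl]lithium (not isolated) | COc1c(C)cc(O[Si](C(C)C)(C(C)C)C(C)C)cc1[Li] | intermediate
14 | [2-methoxy-3-methyl-5-(triisopropylsilyloxy)phenyl]methanol | COc1c(C)cc(O[Si](C(C)C)(C(C)C)C(C)C)cc1CO | intermediate
15 | [3-(chloromethyl)-4-methoxy-5-methylphenoxy]triisopropylsilane | COc1c(C)cc(O[Si](C(C)C)(C(C)C)C(C)C)cc1CCl | intermediate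
16 | but-3-yn-1-ol | C#CCCO | starting material
17 | (E)-alkenylalane from 16: dimethylaluminium on the alkene terminus cis to the new methyl group, alcohol as its dimethylaluminium alkoxide (not isolated) | C[Al](C)/C=C(\C)CCO[Al](C)C | intermediate
18 | (3E)-5-[2-methoxy-3-methyl-5-(triisopropylsilyloxy)phenyl]-3-methylpent-3-en-1-ol | COc1c(C)cc(O[Si](C(C)C)(C(C)C)C(C)C)cc1C/C=C(\C)CCO | intermediate
19 | (3E)-5-[2-methoxy-3-methyl-5-(triisopropylsilyloxy)phenyl]-3-methylpent-3-enal | COc1c(C)cc(O[Si](C(C)C)(C(C)C)C(C)C)cc1C/C=C(\C)CC=O | intermediate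
20 | (6E)-8-[2-methoxy-3-methyl-5-(triisopropylsilyloxy)phenyl]-6-methyloct-6-en-2-yn-4-ol (racemic at C4) | COc1c(C)cc(O[Si](C(C)C)(C(C)C)C(C)C)cc1C/C=C(\C)CC(O)C#CC | intermediate
21 | (E)-alkenylzirconocene chloride from 20, zirconium on C2 trans to C4, alcohol as its zirconocene chloride alkoxide, cyclopentadienyl rings drawn σ-bonded (not isolated) | COc1c(C)cc(O[Si](C(C)C)(C(C)C)C(C)C)cc1C/C=C(\C)CC(O[Zr](Cl)(C1C=CC=C1)C1C=CC=C1)/C=C(\C)[Zr](Cl)(C1C=CC=C1)C1C=CC=C1 | intermediate
22 | (2E,6E)-2-iodo-8-[2-methoxy-3-methyl-5-(triisopropylsilyloxy)phenyl]-6-methylocta-2,6-dien-4-ol (racemic at C4) | COc1c(C)cc(O[Si](C(C)C)(C(C)C)C(C)C)cc1C/C=C(\C)CC(O)/C=C(\C)I | intermediate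
23 | 9-[3-[(2S)-2,6,6-trimethyl-3-oxo-3,6-dihydro-2H-pyran-2-yl]propyl]-9-borabicyclo[3.3.1]nonane (not isolated) | B1(CCC[C@]2(C)OC(C)(C)C=CC2=O)C2CCCC1CCC2 | intermediate
24 | (2S)-2-[(4E,8E)-6-hydroxy-10-[2-methoxy-3-methyl-5-(triisopropylsilyloxy)phenyl]-4,8-dimethyldeca-4,8-dien-1-yl]-2,6,6-trimethyl-2H-pyran-3(6H)-one (epimers at the carbinol) | COc1c(C)cc(O[Si](C(C)C)(C(C)C)C(C)C)cc1C/C=C(\C)CC(O)/C=C(\C)CCC[C@]1(C)OC(C)(C)C=CC1=O | intermediate
25 | (2S)-2-[(4E,8E)-10-[2-methoxy-3-methyl-5-(triisopropylsilyloxy)phenyl]-4,8-dimethyl-6-oxodeca-4,8-dien-1-yl]-2,6,6-trimethyl-2H-pyran-3(6H)-one | COc1c(C)cc(O[Si](C(C)C)(C(C)C)C(C)C)cc1C/C=C(\C)CC(=O)/C=C(\C)CCC[C@]1(C)OC(C)(C)C=CC1=O | intermediate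
26 | (2S)-2-[(4E,8E)-10-(5-hydroxy-2-methoxy-3-methylphenyl)-4,8-dimethyl-6-oxodeca-4,8-dien-1-yl]-2,6,6-trimethyl-2H-pyran-3(6H)-one (CNP0160516.1) | COc1c(C)cc(O)cc1C/C=C(\C)CC(=O)/C=C(\C)CCC[C@]1(C)OC(C)(C)C=CC1=O | target

Total step count: 16
Longest linear sequence: 10 steps (steps 7 to 16, from 4-methoxy-3-methylphenol). The pyranone branch runs through steps 2 to 6 and then 14 to 16; step 1 feeds step 4.

Steps most likely to fail

Step 4. What may go wrong: migration or loss of the silyl group before the carbenoid is formed, so that the freed secondary hydroxyl closes a five-membered ring, or protodesilylation of the enol ether by the free alcohol before the aldol takes place. The fallback sets out from 4 and comes back at 9, and it reverses the order of the two bond formations. Rh2(OAc)4-catalysed intermolecular O–H insertion of 4 into 1,1-dimethoxy-2-methylpropan-2-ol F1 (made from commercial 1,1-dimethoxypropan-2-one and MeMgBr) in benzene at reflux should give allyl 2-[(1,1-dimethoxy-2-methylpropan-2-yl)oxy]-3-oxobutanoate F2. C-Methylation (MeI, K2CO3, acetone) should give allyl 2-[(1,1-dimethoxy-2-methylpropan-2-yl)oxy]-2-methyl-3-oxobutanoate F3. Aqueous trifluoroacetic acid should unmask allyl 2-methyl-2-[(2-methyl-1-oxopropan-2-yl)oxy]-3-oxobutanoate F4, whose only enolisable position is the acetyl methyl group. Acid-catalysed intramolecular aldol condensation (TsOH, toluene, reflux) onto the non-enolisable aldehyde should then close the ring and give 9.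

Step 6. What may go wrong: poor facial selectivity on the α-alkoxy dienolate, giving low enantiomeric purity, or protonation of the enolate before allylation. The fallback sets out from 9 and comes back at 10, and it replaces asymmetric catalysis by resolution. Pd(PPh3)4 in THF should convert 9 by the same decarboxylative allylation, without a chiral ligand, into racemic 2-allyl-2,6,6-trimethyl-2H-pyran-3(6H)-one F5. Preparative chromatography on a chiral stationary phase (supercritical CO2 with an alcohol modifier) should separate 10 from its antipode (2R)-2-allyl-2,6,6-trimethyl-2H-pyran-3(6H)-one F6.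

Step 14. What may go wrong: reduction of the ring enone by the borane in competition with hydroboration, or slow transmetalation with loss of iodine from 22 by protodehalogenation. The fallback sets out from 10 and comes back at 25, and it carries the ring ketone at the alcohol level through the coupling. Luche reduction (NaBH4, CeCl3·7H2O, MeOH, 0 °C) should give (2S)-2-allyl-2,6,6-trimethyl-3,6-dihydro-2H-pyran-3-ol F7 as a mixture of C3 epimers. 9-BBN (2.2 equiv) should give the O-boryl B-alkyl borane F8, which under the coupling conditions of step 14 should react with 22 to give (2S)-2-[(4E,8E)-6-hydroxy-10-[2-methoxy-3-methyl-5-(triisopropylsilyloxy)phenyl]-4,8-dimethyldeca-4,8-dien-1-yl]-2,6,6-trimethyl-3,6-dihydro-2H-pyran-3-ol F9. The Dess–Martin oxidation of step 15, run with a double charge of oxidant, should oxidise both allylic alcohols and arrive at 25.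

Further compounds
F1 | step 4 | 1,1-dimethoxy-2-methylpropan-2-ol | COC(OC)C(C)(C)O
F2 | step 4 | allyl 2-[(1,1-dimethoxy-2-methylpropan-2-yl)oxy]-3-oxobutanoate (racemic) | CC(=O)C(OC(C)(C)C(OC)OC)C(=O)OCC=C
F3 | step 4 | allyl 2-[(1,1-dimethoxy-2-methylpropan-2-yl)oxy]-2-methyl-3-oxobutanoate (racemic) | CC(=O)C(C)(OC(C)(C)C(OC)OC)C(=O)OCC=C
F4 | step 4 | allyl 2-methyl-2-[(2-methyl-1-oxopropan-2-yl)oxy]-3-oxobutanoate (racemic) | CC(=O)C(C)(OC(C)(C)C=O)C(=O)OCC=C
F5 | step 6 | racemic 2-allyl-2,6,6-trimethyl-2H-pyran-3(6H)-one | C=CCC1(C)OC(C)(C)C=CC1=O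
F6 | step 6 | (2R)-2-allyl-2,6,6-trimethyl-2H-pyran-3(6H)-one | C=CC[C@@]1(C)OC(C)(C)C=CC1=O
F7 | step 14 | (2S)-2-allyl-2,6,6-trimethyl-3,6-dihydro-2H-pyran-3-ol (C3 epimers) | C=CC[C@]1(C)OC(C)(C)C=CC1O
F8 | step 14 | 9-[3-[(2S)-3-(9-borabicyclo[3.3.1]nonan-9-yloxy)-2,6,6-trimethyl-3,6-dihydro-2H-pyran-2-yl]propyl]-9-borabicyclo[3.3.1]nonane | B1(CCC[C@]2(C)OC(C)(C)C=CC2OB2C3CCCC2CCC3)C2CCCC1CCC2
F9 | step 14 | (2S)-2-[(4E,8E)-6-hydroxy-10-[2-methoxy-3-methyl-5-(triisopropylsilyloxy)phenyl]-4,8-dimethyldeca-4,8-dien-1-yl]-2,6,6-trimethyl-3,6-dihydro-2H-pyran-3-ol | COc1c(C)cc(O[Si](C(C)C)(C(C)C)C(C)C)cc1C/C=C(\C)CC(O)/C=C(\C)CCC[C@]1(C)OC(C)(C)C=CC1O
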